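The constants are those of an exercise; the result is computed.

In this flask the added ligand slightly outnumbers the catalyst, so before you repeat the run, ask how much of the catalyst it leaves at work.

substrate 0.050 M; coupling partner 0.150 M; free catalyst 0.50 mM; added ligand 0.56 mM

    substrate + free catalyst ⇌ catalyst intermediate A (K1 = 8.3 L mol⁻¹, k1 = 49 L mol⁻¹ s⁻¹)
    coupling partner + catalyst intermediate A → catalyst intermediate B (k2 = 13 L mol⁻¹ s⁻¹)
    catalyst intermediate B → catalyst intermediate C (k3 = 8.7 s⁻¹)
    catalyst intermediate C ⇌ free catalyst + product (K4 = 0.046 M, k4 = 7.1 s⁻¹)
    free catalyst + added ligand ⇌ idle complex, settled at all times (K5 = 12000 L mol⁻¹)

- the form that holds most of the catalyst when 5.0 % of the substrate are converted (catalyst intermediate A / idle complex / free catalyst / catalyst intermediate B / catalyst intermediate C)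
- its share of the catalyst then
- factor on the rate of making product when 5.0 % of the substrate are converted if coupling partner is charged twice over
- factor on the rate when 5.0 % of the substrate are converted if free catalyst is charged at 5.0 mM instead

The decision for your next run is whether to leave the catalyst charge as it is or raise it to 5.0 mM, and it hangs on one quantity, which I reckon here with substrate and coupling partner taken as charged and with the return of product neglected.

Catalyst intermediate A is made from free catalyst at 2.45 s⁻¹, and it is lost by reversal at 5.90 s⁻¹ and onward at 1.95 s⁻¹. So it stands at 0.312 of the free catalyst. Catalyst intermediate B and catalyst intermediate C follow from catalyst intermediate A, as that onward rate stands to 8.7 s⁻¹ and to 7.1 s⁻¹. The whole working round, free catalyst included, therefore counts 1.47 times the free catalyst.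

The idle complex stands at balance with free catalyst and with the added ligand that remains unbound. Setting round plus idle complex equal to the charge gives a quadratic, and its root is 23.5 %. This is the free share, the fraction of the catalyst charge that stands as free catalyst. It is the thing to watch: in this reckoning, with substrate and coupling partner held fixed, the rate follows the free share times the charge. The idle share then comes to 65.5 %, more than the 34.5 % left in the round. My reckoning stops there.

The forecast names idle complex at 65 %, between 62 % and 68 %, so my idle share lies slightly above its figure. For twice the coupling partner it gives a factor of 1.6, between 1.5 and 1.7. For the larger catalyst charge it gives 25.6, between 23 and 28, on the ground that the charge “swamps the ligand and frees about 25 times as much active catalyst”.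

The simulation gives idle complex at 65.2 % of the catalyst and a factor of 1.60 for the doubled coupling partner. At 0.598 min that share sits outside the working round, while free catalyst, the resting state of the round, holds 23.2 %, more than any catalyst intermediate. Carried to the flask charged at 5.0 mM, the same root gives a free share of 60.7 %, which is 25.8 times the free catalyst of the first flask. In that flask the rate came out at 25.1 times the rate of the first.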